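## Structural features

Bleochrin B (16) is an achiral pentaphenol built on a bibenzyl. Ring A and ring B are joined by the two-carbon bridge A1–Cα–Cβ–B1, and four 4-hydroxybenzyl groups hang on CH2 links, three on ring A (A2, A4, A6) and one on ring B (B6). Ring A is hexasubstituted: besides the bridge and the three benzyl groups it carries a free hydroxyl at A3 and the only methyl ether at A5, so each of its benzyl groups is flanked on both sides. Ring B is 1,2,4-trisubstituted, with its hydroxyl at B3 meta to the bridge and para to the B6 benzyl group. There is no stereocentre, so no neighbouring stereocentres have to be related; the problem is regiochemistry, crowding, and keeping one OMe distinct from five OH. The fragile parts are the electron-rich phenols (air oxidation under base) and the aryl–CH2–aryl bonds on ring A, which stand ortho or para to oxygen at both ends and can lose a 4-hydroxybenzyl cation after ipso-protonation in strong acid. The real difficulty is to place three identical groups on the crowded positions A2, A4 and A6 without touching ring B. The key step uses this repetition: A2, A4 and A6 are the two ortho positions and the para position of the A3 oxygen, so their CH2 carbons can be introduced by electrophilic substitution, and the three outer CH2–C(aryl) bonds, one atom away from the congested ring, can then be formed together from a 2,4,6-tris(chloromethyl) ring A and three molecules of one 4-oxygenated aryl bromide.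

## Logic of the disconnections

16 ⇒ 15 ⇒ 14. The last cuts are C–O bonds: the five O–CH2Ph bonds of 15 and the O–acyl bond at A3 of 14. One neutral hydrogenolysis frees all five phenols and avoids acid, which would endanger the aryl–CH2–aryl bonds of ring A. Benzyl ethers are also inert to the acylating agent of the amine dealkylation and to the zinc salts formed at the anode, and they are already present in the purchased building blocks 4 and 13. The gain is a non-phenolic, easily purified 14. The demands are that hydrogenolysis spares the diarylmethane C–C bonds and the A5 methyl ether, and that a small hydride reaches the hindered ester at A3.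

14 ⇒ 12 + three molecules of 13. The three CH2–C(aryl) bonds on A2, A4 and A6 are cut, not the ring A–CH2 bonds. These bonds lie outside the crowded ring, the three groups are identical, and one operation can make all of them. The gain is the removal of three aryl rings at once, leaving a bibenzyl with three one-carbon handles. The forward step must couple three times per molecule and favour cross-coupling over homocoupling; 12 must not ionise, which is why the A3 oxygen carries an acyl group and not an alkyl or acetal group.

12 ⇒ 11 ⇒ 10 ⇒ 9. The cuts are three C–Cl bonds (traced back to C–N bonds), the O–acyl bond at A3, and the three ring A–CH2 bonds. In 9 the positions A2, A4 and A6 are ortho, ortho and para to the free A3 hydroxyl and also ortho or para to the A5 methoxy group, so all three carbons can be delivered by one-carbon iminium electrophiles in a Mannich reaction. The amino groups serve as latent leaving groups. The gain is that 9 has a ring A with only three substituents. The demands are a complete threefold substitution at flanked positions that leaves ring B alone, and O-acylation before amine activation, because a free ortho-aminomethyl phenol would eliminate to a quinone methide. The cap has to be an acyl group, since an alkylating agent would quaternise the amines.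

9 ⇒ 6 + 7 (through 8). The bond A1–Cα is cut. It is an sp2–sp3 bond to an unhindered aryl bromide whose bromine is meta to both oxygen substituents, and the cut divides the molecule into its two ring systems and delivers the free phenol needed for the next step. The forward step must hydroborate the vinyl group of 6 at the terminal carbon and couple the alkylborane in the presence of a phenoxide.

6 ⇒ 3 + 4 (through 5). The bond B6–CH2 is cut. The bromine of 3 marks B6, and 4 already contains the CH2 carbon and the protected phenol ring. The gain is a one-step assembly of the diarylmethane of ring B. The demands are zinc insertion without Wurtz coupling and a cross-coupling that does not involve the vinyl group.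

3 ⇒ 2 ⇒ 1. The Cα=Cβ double bond is cut (Cβ is the formyl carbon of 1), then the O–CH2Ph bond. 1 already holds the formyl group, the bromine and the hydroxyl in the 1,2,4-relationship of B1, B6 and B3. The olefination is placed before the zinc chemistry because 5 would add to the aldehyde of 2.

## Other disconnections considered

In this section ring atoms are written "position A2", and compounds of the alternatives "compound A2".

Alternative 1: The cut goes through the ring–CH2 bonds at positions A2 and A6 and through the bond from position A1 to Cα. Forward, the iodoarene compound A2 (iodine at position A1, one benzyl group already at position A4), two molecules of the benzyl chloride compound A3 and the ring B styrene compound A4 would be combined under palladium catalysis with a strained bicyclic alkene as transient mediator (Catellani reaction). The arylpalladium species would be relayed to both ortho C–H bonds, each would be benzylated, and a terminating Heck reaction would give the E-stilbene compound A1.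
- In its favour: three C–C bonds on ring A and the union of the two ring systems in one operation, an iodide with two free ortho positions as the relay requires, and no organoboron or organozinc reagent.
- Against it here: each C–H bond to be activated is wedged between the palladium-bearing carbon and an oxygen substituent, where this relay is slowest. The electron-rich compound A3 can add to zerovalent palladium directly and be lost in a benzyl Heck reaction with compound A4. Only two of the three identical benzyl groups are made, so the third needs its own directed metalation and benzylation. Compound A1 still has to be hydrogenated.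
- Comparison: on step economy the alternative is the better one, since the whole carbon skeleton arises in one step from compound A2 and, with benzyl ethers, alkene reduction and deprotection could be one hydrogenation. On structure the chosen plan is better: it makes the CH2–aryl bonds away from the crowded ring and leaves the ring–CH2 bonds to a phenol-directed Mannich reaction. On mechanism the alternative needs a strict order of many organometallic events in one flask, with tetravalent palladium intermediates and four competing components; the chosen plan repeats one catalytic cycle at three independent sites.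

Alternative 2: The cut removes both ring-to-bridge bonds, position A1–Cα and Cβ–position B1, leaving a two-carbon linchpin. Forward, the ring A aryllithium compound A6 would add to the vinylboronic ester compound A7 to give a boron ate complex. A palladium bisphosphine catalyst, after oxidative addition to the ring B triflate compound A8, would induce the 1,2-shift of the ring A aryl group from boron to Cα, and reductive elimination would form the bond from Cβ to position B1. The product would be the racemic benzylic boronic ester compound A5.
- In its favour: two complete halves are joined late and under mild conditions, both bridge bonds form together, and the three components can be varied independently.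
- Against it here: the migrating carbon is flanked by two benzyl groups, so ate formation and the shift are sterically burdened. The aryllithium sits next to doubly benzylic C–H bonds that can quench it by proton transfer. A boron-bearing stereocentre is created that the achiral target does not need, and it costs a protodeboronation step. Compound A6 presupposes a ring A that already carries all three benzyl groups, so the hardest part of the molecule is not addressed.
- Comparison: on the union of the two ring systems the alternative is the equal of the chosen plan, since both make the bridge in one pot from a vinyl unit. On structure it moves the difficulty into the preparation of compound A6. On mechanism the metallate shift is elegant but sensitive to ortho substitution. On step economy it is longer by the protodeboronation and by a separate threefold benzylation of ring A.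

Alternative 3: The cut goes through ring B itself, at the bonds between positions B1 and B2 and between positions B5 and B6. Forward, the ynone compound A10 and the Danishefsky diene compound A11 would undergo a Diels–Alder addition; loss of the methoxy group as the alcohol and desilylation would aromatise the adduct to the 4-hydroxybenzophenone compound A9.
- In its favour: the polarity of the diene fixes the ring B pattern (its nucleophilic terminus bonds to the β-carbon of the ynone), no transition metal is needed, and the ring B phenol emerges unprotected.
- Against it here: the benzylic carbon at position B6 is formed as a ketone and must be deoxygenated in one or two further steps, under conditions that the acetal ethers of compound A9 tolerate poorly. Compound A10 needs a fully benzylated ring A with a homopropargyl chain, which makes the sequence long and linear. A benzene ring with the correct pattern can simply be bought (1).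
- Comparison: on structure the alternative is the equal of the chosen plan in regiochemical certainty for ring B, and it saves one protecting group. On mechanism its key step, a thermal pericyclic reaction, is more predictable than a threefold radical cross-coupling, and on this point it is the better one. On step economy it is clearly worse, and like alternative 2 it leaves the congestion of ring A untouched.

Key step: step 8

Remark on the chemistry: the five phenols are carried as benzyl ethers and the A3 oxygen as a pivalate; this is a choice of spectator groups only, and the carbon skeletons of 12 and 14 and the three bonds formed in step 8 are unchanged. Step 8 consumes three molecules of 13 for each molecule of 12; one stands on its Reactants line and the other two on its line of atom-adding reagents.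

## Route

Step 1
Reactants: 1 2-bromo-5-hydroxybenzaldehyde
Product: 2 5-(benzyloxy)-2-bromobenzaldehyde
Conditions: BnBr, K2CO3, DMF, 25 °C
Reagents that add atoms: benzyl bromide, BrCc1ccccc1
Why: Williamson ether synthesis; the phenoxide is alkylated by the primary benzylic bromide, and the aldehyde and the aryl bromide are inert to carbonate in DMF.

Step 2
Reactants: 2 5-(benzyloxy)-2-bromobenzaldehyde
Product: 3 4-(benzyloxy)-1-bromo-2-ethenylbenzene
Conditions: Ph3PCH3Br, KOtBu, THF, 0 to 25 °C
Reagents that add atoms: methyltriphenylphosphonium bromide, C[P+](c1ccccc1)(c1ccccc1)c1ccccc1.[Br-]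
Why: Wittig methylenation of an aromatic aldehyde with the unstabilised ylide; the aryl bromide and the benzyl ether do not react, and no stereochemical issue arises with a terminal alkene.

Step 3
Reactants: 3 4-(benzyloxy)-1-bromo-2-ethenylbenzene; 4 1-(benzyloxy)-4-(chloromethyl)benzene
Product: 6 4-(benzyloxy)-1-[4-(benzyloxy)benzyl]-2-ethenylbenzene, via [4-(benzyloxy)benzyl]zinc chloride 5 (not isolated)
Conditions: 4, Zn dust, LiCl, THF, 25 °C; then 3, Pd(OAc)2 (2 mol%), SPhos (4 mol%), THF, 25 to 50 °C
Reagents that add atoms: none
Why: LiCl-assisted zinc insertion into the benzylic chloride followed by Negishi coupling with the aryl bromide. Transmetalation from zinc to the arylpalladium bromide should outrun any Heck insertion of the vinyl group, because no base is present to turn a Heck cycle over.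

Step 4
Reactants: 6 4-(benzyloxy)-1-[4-(benzyloxy)benzyl]-2-ethenylbenzene; 7 3-bromo-5-methoxyphenol
Product: 9 3-{2-[5-(benzyloxy)-2-[4-(benzyloxy)benzyl]phenyl]ethyl}-5-methoxyphenol, via 9-alkyl-9-borabicyclo[3.3.1]nonane 8 (not isolated)
Conditions: 9-BBN, THF, 0 to 25 °C; then 7, PdCl2(dppf) (5 mol%), K3PO4 (3 M aq), DMF, 70 °C
Reagents that add atoms: none
Why: Hydroboration of the styrene with 9-BBN places boron on the terminal carbon, and a B-alkyl Suzuki–Miyaura coupling then forms A1–Cα. The bromine of 7 is meta to both oxygen substituents, so the phenoxide formed under the basic conditions should hardly slow oxidative addition.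

Step 5
Reactants: 9 3-{2-[5-(benzyloxy)-2-[4-(benzyloxy)benzyl]phenyl]ethyl}-5-methoxyphenol
Product: 10 3-{2-[5-(benzyloxy)-2-[4-(benzyloxy)benzyl]phenyl]ethyl}-2,4,6-tris[(dimethylamino)methyl]-5-methoxyphenol
Conditions: Me2NH (40% aq, excess), CH2O (37% aq, excess), EtOH/1,4-dioxane, 90 °C, sealed tube
Reagents that add atoms: formaldehyde, C=O; dimethylamine, CNC
Why: Threefold phenol Mannich reaction (three molecules of each reagent are built in); A2, A4 and A6 are the ortho, ortho and para positions of the free hydroxyl and are further activated by the A5 methoxy group. The benzyl-ether rings carry no free hydroxyl and should not be attacked by the iminium ion; excess reagent and heat are meant to drive the third, para substitution.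

Step 6
Reactants: 10 3-{2-[5-(benzyloxy)-2-[4-(benzyloxy)benzyl]phenyl]ethyl}-2,4,6-tris[(dimethylamino)methyl]-5-methoxyphenol
Product: 11 3-{2-[5-(benzyloxy)-2-[4-(benzyloxy)benzyl]phenyl]ethyl}-2,4,6-tris[(dimethylamino)methyl]-5-methoxyphenyl pivalate
Conditions: PivCl (1.2 equiv), Et3N, DMAP (cat.), CH2Cl2, 0 to 25 °C
Reagents that add atoms: pivaloyl chloride, CC(C)(C)C(=O)Cl
Why: DMAP-catalysed O-acylation of the phenol; an acyl chloride reacts only reversibly with the three tertiary amines, whereas an alkylating agent would quaternise them. The pivalate blocks quinone methide formation in the next step and lowers the donor strength of the A3 oxygen.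

Step 7
Reactants: 11 3-{2-[5-(benzyloxy)-2-[4-(benzyloxy)benzyl]phenyl]ethyl}-2,4,6-tris[(dimethylamino)methyl]-5-methoxyphenyl pivalate
Product: 12 3-{2-[5-(benzyloxy)-2-[4-(benzyloxy)benzyl]phenyl]ethyl}-2,4,6-tris(chloromethyl)-5-methoxyphenyl pivalate
Conditions: ClCO2Et (6 equiv), NaHCO3 (solid), CH2Cl2, 0 to 25 °C, 11 added slowly to the chloroformate
Reagents that add atoms: ethyl chloroformate, CCOC(=O)Cl
Why: Chloroformate dealkylation of tertiary benzylic amines (von Braun-type), once at each of the three sites: N-acylation gives an acylammonium chloride, and chloride attacks the benzylic carbon, which is activated by the ortho or para methoxy group, releasing a carbamate. The benzylic C–N bond cleaves in preference to N–CH3, and inverse addition keeps unreacted amine from being alkylated by the chloride already formed.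

Step 8
Reactants: 12 3-{2-[5-(benzyloxy)-2-[4-(benzyloxy)benzyl]phenyl]ethyl}-2,4,6-tris(chloromethyl)-5-methoxyphenyl pivalate; 13 1-(benzyloxy)-4-bromobenzene (three molecules are incorporated)
Product: 14 3-{2-[5-(benzyloxy)-2-[4-(benzyloxy)benzyl]phenyl]ethyl}-2,4,6-tris[4-(benzyloxy)benzyl]-5-methoxyphenyl pivalate
Conditions: NiBr2(dme) (15 mol%), 4,4'-di-tert-butyl-2,2'-bipyridine (18 mol%), 13 (6 equiv), n-Bu4NBr, DMA, undivided cell, Zn anode, Ni-foam cathode, constant current (about 7 F/mol), 25 °C, 12 added by syringe pump during the electrolysis
Reagents that add atoms: 1-(benzyloxy)-4-bromobenzene 13 (second and third molecule), Brc1ccc(OCc2ccccc2)cc1.Brc1ccc(OCc2ccccc2)cc1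
Why: At the cathode the divalent nickel bipyridine complex takes up two electrons, and the zerovalent nickel so formed inserts into the C–Br bond of 13 to give a divalent arylnickel bromide. Monovalent nickel removes chlorine from one chloromethyl group of 12; the benzylic radical combines with the arylnickel bromide, and the trivalent aryl(benzyl)nickel complex collapses by reductive elimination to the CH2–aryl bond and monovalent nickel, which re-enters the cycle. The cycle runs once at each chloromethyl group, so three molecules of 13 are consumed for each molecule of 12 and their bromine and the three chlorines leave as zinc halides at the anode. The closest known reaction type is the nickel-catalysed electroreductive cross-electrophile coupling of benzyl chlorides with aryl bromides, run here three times on one substrate at independent sites. No ring is closed and no stereocentre is formed. The selectivity required is cross-coupling over benzyl–benzyl and aryl–aryl homocoupling; it rests on the two different activation modes (two-electron insertion for the sp2 bromide, halogen abstraction for the benzylic chloride), on the excess of 13 and on the slow feed of 12, which keeps the radical concentration small against a standing pool of arylnickel. Because each chloromethyl group stands meta to the other two, no quinodimethane can form and no intramolecular benzyl–benzyl coupling is geometrically possible, while the acyl group on the A3 oxygen lowers the tendency of the chlorides to ionise and should be inert towards nickel bipyridine species at 25 °C. The bonds are made one carbon away from the hexasubstituted ring, so the two ortho neighbours of every CH2 group should not hinder the nickel centre.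

Step 9
Reactants: 14 3-{2-[5-(benzyloxy)-2-[4-(benzyloxy)benzyl]phenyl]ethyl}-2,4,6-tris[4-(benzyloxy)benzyl]-5-methoxyphenyl pivalate
Product: 15 3-{2-[5-(benzyloxy)-2-[4-(benzyloxy)benzyl]phenyl]ethyl}-2,4,6-tris[4-(benzyloxy)benzyl]-5-methoxyphenol
Conditions: LiAlH4, THF, 0 to 25 °C; aqueous potassium sodium tartrate work-up
Reagents that add atoms: none
Why: Hydride reduction of an aryl ester; the small hydride should reach the carbonyl although the aryl oxygen is flanked by two benzyl groups, and benzyl ethers, the methyl ether and the diarylmethanes are inert to LiAlH4.

Step 10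
Reactants: 15 3-{2-[5-(benzyloxy)-2-[4-(benzyloxy)benzyl]phenyl]ethyl}-2,4,6-tris[4-(benzyloxy)benzyl]-5-methoxyphenol
Product: 16 bleochrin B, 3-{2-[5-hydroxy-2-(4-hydroxybenzyl)phenyl]ethyl}-2,4,6-tris(4-hydroxybenzyl)-5-methoxyphenol
Conditions: H2 (1 atm), 10% Pd/C, EtOAc/MeOH, 25 °C
Reagents that add atoms: none
Why: Catalytic hydrogenolysis of five aryl benzyl ethers under neutral conditions; the diarylmethane C–C bonds and the methyl ether are not cleaved, and no acid touches the 4-hydroxybenzyl groups of ring A.

## Compound list

1 | 2-bromo-5-hydroxybenzaldehyde | O=Cc1cc(O)ccc1Br | starting material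
2 | 5-(benzyloxy)-2-bromobenzaldehyde | O=Cc1cc(OCc2ccccc2)ccc1Br | intermediate
3 | 4-(benzyloxy)-1-bromo-2-ethenylbenzene | C=Cc1cc(OCc2ccccc2)ccc1Br | intermediate
4 | 1-(benzyloxy)-4-(chloromethyl)benzene | ClCc1ccc(OCc2ccccc2)cc1 | starting material
5 | [4-(benzyloxy)benzyl]zinc chloride (not isolated) | Cl[Zn]Cc1ccc(OCc2ccccc2)cc1 | intermediate
6 | 4-(benzyloxy)-1-[4-(benzyloxy)benzyl]-2-ethenylbenzene (ring B styrene) | C=Cc1cc(OCc2ccccc2)ccc1Cc1ccc(OCc2ccccc2)cc1 | intermediate
7 | 3-bromo-5-methoxyphenol | COc1cc(O)cc(Br)c1 | starting material
8 | 9-{2-[5-(benzyloxy)-2-[4-(benzyloxy)benzyl]phenyl]ethyl}-9-borabicyclo[3.3.1]nonane (not isolated) | C(Cc1cc(OCc2ccccc2)ccc1Cc1ccc(OCc2ccccc2)cc1)B1C2CCCC1CCC2 | intermediate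
9 | 3-{2-[5-(benzyloxy)-2-[4-(benzyloxy)benzyl]phenyl]ethyl}-5-methoxyphenol (bibenzyl phenol) | COc1cc(O)cc(CCc2cc(OCc3ccccc3)ccc2Cc2ccc(OCc3ccccc3)cc2)c1 | intermediate
10 | 3-{2-[5-(benzyloxy)-2-[4-(benzyloxy)benzyl]phenyl]ethyl}-2,4,6-tris[(dimethylamino)methyl]-5-methoxyphenol | COc1c(CN(C)C)c(O)c(CN(C)C)c(CCc2cc(OCc3ccccc3)ccc2Cc2ccc(OCc3ccccc3)cc2)c1CN(C)C | intermediate
11 | 3-{2-[5-(benzyloxy)-2-[4-(benzyloxy)benzyl]phenyl]ethyl}-2,4,6-tris[(dimethylamino)methyl]-5-methoxyphenyl pivalate | COc1c(CN(C)C)c(OC(=O)C(C)(C)C)c(CN(C)C)c(CCc2cc(OCc3ccccc3)ccc2Cc2ccc(OCc3ccccc3)cc2)c1CN(C)C | intermediate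
12 | 3-{2-[5-(benzyloxy)-2-[4-(benzyloxy)benzyl]phenyl]ethyl}-2,4,6-tris(chloromethyl)-5-methoxyphenyl pivalate (precursor of the key step) | COc1c(CCl)c(OC(=O)C(C)(C)C)c(CCl)c(CCc2cc(OCc3ccccc3)ccc2Cc2ccc(OCc3ccccc3)cc2)c1CCl | intermediate
13 | 1-(benzyloxy)-4-bromobenzene | Brc1ccc(OCc2ccccc2)cc1 | starting material
14 | 3-{2-[5-(benzyloxy)-2-[4-(benzyloxy)benzyl]phenyl]ethyl}-2,4,6-tris[4-(benzyloxy)benzyl]-5-methoxyphenyl pivalate (product of the key step) | COc1c(Cc2ccc(OCc3ccccc3)cc2)c(OC(=O)C(C)(C)C)c(Cc2ccc(OCc3ccccc3)cc2)c(CCc2cc(OCc3ccccc3)ccc2Cc2ccc(OCc3ccccc3)cc2)c1Cc1ccc(OCc2ccccc2)cc1 | intermediate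
15 | 3-{2-[5-(benzyloxy)-2-[4-(benzyloxy)benzyl]phenyl]ethyl}-2,4,6-tris[4-(benzyloxy)benzyl]-5-methoxyphenol | COc1c(Cc2ccc(OCc3ccccc3)cc2)c(O)c(Cc2ccc(OCc3ccccc3)cc2)c(CCc2cc(OCc3ccccc3)ccc2Cc2ccc(OCc3ccccc3)cc2)c1Cc1ccc(OCc2ccccc2)cc1 | intermediate
16 | bleochrin B, 3-{2-[5-hydroxy-2-(4-hydroxybenzyl)phenyl]ethyl}-2,4,6-tris(4-hydroxybenzyl)-5-methoxyphenol | COc1c(Cc2ccc(O)cc2)c(O)c(Cc2ccc(O)cc2)c(CCc2cc(O)ccc2Cc2ccc(O)cc2)c1Cc1ccc(O)cc1 | target

## Step count and least certain steps

Total step count: 10 steps. Longest linear sequence: 10 steps (1 to 16); 4, 7 and 13 are bought and enter without steps of their own.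

Step 8 (key step). The most likely failures are benzyl–benzyl homocoupling that links molecules of 12 into oligomers, hydrodechlorination of a chloromethyl group to methyl, and stalling after one or two couplings because insertion of nickel into the electron-rich bromide 13 is slow relative to radical formation. The fallback sets out from 12 and comes back at 14. It forms the same three CH2–aryl bonds by a redox-neutral two-electron process: a threefold Suzuki–Miyaura coupling of 12 with commercial [4-(benzyloxy)phenyl]boronic acid (Pd(OAc)2, SPhos, K3PO4, toluene/water, 70 °C). Oxidative addition of zerovalent palladium to the benzylic C–Cl bond and transmetalation from boron leave no radical pathway for dimerisation. This fallback makes no compound outside the list (F0).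

Step 5. The substitution may stop after the two ortho aminomethylations, because the para position A6 is flanked by the methoxy group and the bridge. At high temperature a Mannich base may also alkylate unreacted phenol through a quinone methide and give diarylmethane oligomers. The fallback sets out from 9 and comes back at 11. Electrophilic bromination of the strongly activated ring A with NBS (3 equiv, MeCN, 0 °C) would give 3-{2-[5-(benzyloxy)-2-[4-(benzyloxy)benzyl]phenyl]ethyl}-2,4,6-tribromo-5-methoxyphenol F1. Pivaloylation (PivCl, Et3N, DMAP, CH2Cl2) would give 3-{2-[5-(benzyloxy)-2-[4-(benzyloxy)benzyl]phenyl]ethyl}-2,4,6-tribromo-5-methoxyphenyl pivalate F2. A threefold Suzuki–Miyaura aminomethylation of F2 with potassium (dimethylaminomethyl)trifluoroborate (Pd(OAc)2, XPhos, Cs2CO3, THF/water, 80 °C) would then install the three CH2NMe2 groups and give 11.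

Step 7. Carbamate expulsion may remain incomplete at one of the three sites. A chloride already formed may quaternise amine that is still unreacted, or ionisation of the electron-rich benzylic positions may lead to Friedel–Crafts alkylation of the benzyloxy rings. The fallback sets out from 11 and comes back at 14. Exhaustive N-methylation with MeOTf (CH2Cl2, 0 °C) would give the tris(trimethylammonium) tris(trifluoromethanesulfonate) F3. Its benzylic C–N bonds would then be coupled with [4-(benzyloxy)phenyl]boronic acid under nickel catalysis (Ni(cod)2, P(o-tol)3, K3PO4, 1,4-dioxane, 40 °C), a known Suzuki–Miyaura coupling of benzylic ammonium salts. This bypasses 12 but forms the same three CH2–aryl bonds.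

Step 4. β-Hydride elimination or protodeboronation of the alkylborane 8 may outrun transmetalation, and oxidative addition to the phenoxide form of 7 may be slow. The fallback sets out from 6 and comes back at 9. A Heck reaction of 6 with 7 (Pd(OAc)2, P(o-tol)3, Et3N, DMF, 100 °C) would give (E)-3-{2-[5-(benzyloxy)-2-[4-(benzyloxy)benzyl]phenyl]ethenyl}-5-methoxyphenol F4. Homogeneous hydrogenation of the stilbene double bond (H2, RhCl(PPh3)3, benzene/EtOH, 25 °C), which spares benzyl ethers, would give 9.

## Further compounds

F0 | step 8 | none | none
F1 | step 5 | 3-{2-[5-(benzyloxy)-2-[4-(benzyloxy)benzyl]phenyl]ethyl}-2,4,6-tribromo-5-methoxyphenol | COc1c(Br)c(O)c(Br)c(CCc2cc(OCc3ccccc3)ccc2Cc2ccc(OCc3ccccc3)cc2)c1Br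
F2 | step 5 | 3-{2-[5-(benzyloxy)-2-[4-(benzyloxy)benzyl]phenyl]ethyl}-2,4,6-tribromo-5-methoxyphenyl pivalate | COc1c(Br)c(OC(=O)C(C)(C)C)c(Br)c(CCc2cc(OCc3ccccc3)ccc2Cc2ccc(OCc3ccccc3)cc2)c1Br
F3 | step 7 | tris(trimethylammonium) tris(trifluoromethanesulfonate) derived from 11 by N-methylation of all three amino groups | COc1c(C[N+](C)(C)C)c(OC(=O)C(C)(C)C)c(C[N+](C)(C)C)c(CCc2cc(OCc3ccccc3)ccc2Cc2ccc(OCc3ccccc3)cc2)c1C[N+](C)(C)C.[O-]S(=O)(=O)C(F)(F)F.[O-]S(=O)(=O)C(F)(F)F.[O-]S(=O)(=O)C(F)(F)F
F4 | step 4 | (E)-3-{2-[5-(benzyloxy)-2-[4-(benzyloxy)benzyl]phenyl]ethenyl}-5-methoxyphenol | COc1cc(O)cc(/C=C/c2cc(OCc3ccccc3)ccc2Cc2ccc(OCc3ccccc3)cc2)c1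
A1 | alternative 1 | (E)-1-{2-[5-(methoxymethoxy)-2-[4-(methoxymethoxy)benzyl]phenyl]ethenyl}-5-methoxy-3-(methoxymethoxy)-2,4,6-tris[4-(methoxymethoxy)benzyl]benzene | COc1c(Cc2ccc(OCOC)cc2)c(OCOC)c(Cc2ccc(OCOC)cc2)c(/C=C/c2cc(OCOC)ccc2Cc2ccc(OCOC)cc2)c1Cc1ccc(OCOC)cc1
A2 | alternative 1 | 5-iodo-1-methoxy-3-(methoxymethoxy)-2-[4-(methoxymethoxy)benzyl]benzene | COc1cc(I)cc(OCOC)c1Cc1ccc(OCOC)cc1
A3 | alternative 1 | 1-(chloromethyl)-4-(methoxymethoxy)benzene | COCOc1ccc(CCl)cc1
A4 | alternative 1 | 2-ethenyl-4-(methoxymethoxy)-1-[4-(methoxymethoxy)benzyl]benzene | C=Cc1cc(OCOC)ccc1Cc1ccc(OCOC)cc1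
A5 | alternative 2 | racemic 2-{1-[3-methoxy-5-(methoxymethoxy)-2,4,6-tris[4-(methoxymethoxy)benzyl]phenyl]-2-[5-(methoxymethoxy)-2-[4-(methoxymethoxy)benzyl]phenyl]ethyl}-4,4,5,5-tetramethyl-1,3,2-dioxaborolane | COc1c(Cc2ccc(OCOC)cc2)c(OCOC)c(Cc2ccc(OCOC)cc2)c(C(Cc2cc(OCOC)ccc2Cc2ccc(OCOC)cc2)B2OC(C)(C)C(C)(C)O2)c1Cc1ccc(OCOC)cc1
A6 | alternative 2 | {3-methoxy-5-(methoxymethoxy)-2,4,6-tris[4-(methoxymethoxy)benzyl]phenyl}lithium | COc1c(Cc2ccc(OCOC)cc2)c(OCOC)c(Cc2ccc(OCOC)cc2)c([Li])c1Cc1ccc(OCOC)cc1
A7 | alternative 2 | 2-ethenyl-4,4,5,5-tetramethyl-1,3,2-dioxaborolane | C=CB1OC(C)(C)C(C)(C)O1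
A8 | alternative 2 | 5-(methoxymethoxy)-2-[4-(methoxymethoxy)benzyl]phenyl trifluoromethanesulfonate | O=S(=O)(Oc1cc(OCOC)ccc1Cc1ccc(OCOC)cc1)C(F)(F)F
A9 | alternative 3 | [4-hydroxy-2-{2-[3-methoxy-5-(methoxymethoxy)-2,4,6-tris[4-(methoxymethoxy)benzyl]phenyl]ethyl}phenyl][4-(methoxymethoxy)phenyl]methanone | COc1c(Cc2ccc(OCOC)cc2)c(OCOC)c(Cc2ccc(OCOC)cc2)c(CCc2cc(O)ccc2C(=O)c2ccc(OCOC)cc2)c1Cc1ccc(OCOC)cc1
A10 | alternative 3 | 5-{3-methoxy-5-(methoxymethoxy)-2,4,6-tris[4-(methoxymethoxy)benzyl]phenyl}-1-[4-(methoxymethoxy)phenyl]pent-2-yn-1-one | COc1c(Cc2ccc(OCOC)cc2)c(OCOC)c(Cc2ccc(OCOC)cc2)c(CCC#CC(=O)c2ccc(OCOC)cc2)c1Cc1ccc(OCOC)cc1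
A11 | alternative 3 | (E)-1-methoxy-3-(trimethylsilyloxy)buta-1,3-diene | CO/C=C/C(=C)O[Si](C)(C)C
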